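Everything rests on opening ring A of the non-prenylated flavone (unit 1) at the C4a–C8a bond. Ring A (C4a, C5, C6, C7, C8, C8a) is an unsubstituted, symmetric phloroglucinol ring that carries its acyl group at C4a, so it can be folded from a linear polycarbonyl chain by a polyketide-type Claisen condensation. The precursor is the complete biaryl: the 7-O-prenyl flavone (unit 2), joined through C8 to ring B, whose acyl group is extended to a 2,4-dioxobutyl chain that ends in a 4-hydroxy-2-pyrone. Mg(OMe)2 unmasks the pyrone and closes ring A in one operation; dilute acid then closes ring C and frees the two MOM-protected phenols.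

Key step: step 12

Remark: 4 and 6 are taken as catalogue compounds; the polycarbonyl compounds 14, 16, 17 and 18 are drawn as keto tautomers although enol, chelate or hemiketal forms should predominate; the target has no stereocentre and its biaryl axis is not configurationally defined, so no stereochemistry has to be set.

Step 1
Reactants: 1 methyl 3-bromo-4-hydroxybenzoate
Product: 2 methyl 3-bromo-4-(methoxymethoxy)benzoate
Conditions: MOMCl (1.5 equiv), i-Pr2NEt (2 equiv), CH2Cl2, 0 °C to rt
Reagents that add atoms: chloromethyl methyl ether (MOMCl), COCCl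
Why: Base-mediated O-alkylation (Williamson-type) of the acidic 4-hydroxyl with the reactive chloromethyl ether should be clean, and the MOM acetal is stable to all the basic steps that follow.

Step 2
Reactants: 2 methyl 3-bromo-4-(methoxymethoxy)benzoate
Product: 3 methyl 4-(methoxymethoxy)-3-(4,4,5,5-tetramethyl-1,3,2-dioxaborolan-2-yl)benzoate
Conditions: B2pin2 (1.2 equiv), PdCl2(dppf) (3 mol %), KOAc (3 equiv), 1,4-dioxane, 90 °C
Reagents that add atoms: bis(pinacolato)diboron, CC1(C)OB(OC1(C)C)B1OC(C)(C)C(C)(C)O1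
Why: Miyaura borylation of the aryl bromide with zerovalent palladium (formed from PdCl2(dppf)) and the weak base KOAc should give the pinacol boronate without touching the ester or the acetal.

Step 3
Reactants: 4 1-[2,4-bis(benzyloxy)-6-hydroxyphenyl]ethan-1-one
Product: 5 1-[4,6-bis(benzyloxy)-2-hydroxy-3-iodophenyl]ethan-1-one
Conditions: NIS (1.0 equiv), CF3CO2H (0.1 equiv), MeCN, 0 °C to rt, dark
Reagents that add atoms: N-iodosuccinimide, O=C1CCC(=O)N1I
Why: Electrophilic aromatic iodination of the phloroglucinol ring should go ortho to the chelated free hydroxyl (C3), the alternative site being flanked by two benzyloxy groups, which places iodine next to the only oxygen that can later close the pyranone.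

Step 4
Reactants: 5 1-[4,6-bis(benzyloxy)-2-hydroxy-3-iodophenyl]ethan-1-one; 6 4-(methoxymethoxy)benzaldehyde
Product: 7 (2E)-1-[4,6-bis(benzyloxy)-2-hydroxy-3-iodophenyl]-3-[4-(methoxymethoxy)phenyl]prop-2-en-1-one
Conditions: 6 (1.2 equiv), KOH (50 % aq, 10 equiv), EtOH, rt; cold 1 M HCl to pH 5
Reagents that add atoms: none
Why: Claisen–Schmidt (crossed aldol) condensation of the methyl ketone enolate with the non-enolisable aldehyde followed by E1cB loss of water should give the E-enone under thermodynamic control, and any flavanone formed by ring closure is equally usable in step 5.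

Step 5
Reactants: 7 (2E)-1-[4,6-bis(benzyloxy)-2-hydroxy-3-iodophenyl]-3-[4-(methoxymethoxy)phenyl]prop-2-en-1-one
Product: 8 5,7-bis(benzyloxy)-8-iodo-2-[4-(methoxymethoxy)phenyl]-4H-chromen-4-one
Conditions: I2 (0.1 equiv), DMSO, 120 °C; aq Na2S2O3 work-up
Reagents that add atoms: none
Why: Iodine-catalysed oxidative cyclisation of a 2'-hydroxychalcone (oxa-Michael closure, α-iodination, loss of HI, DMSO as terminal oxidant) is the standard flavone synthesis, and since the only free hydroxyl is the one next to iodine the halogen must end up at C8, while catalytic iodine keeps HI low enough for the remote MOM ether.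

Step 6
Reactants: 8 5,7-bis(benzyloxy)-8-iodo-2-[4-(methoxymethoxy)phenyl]-4H-chromen-4-one; 3 methyl 4-(methoxymethoxy)-3-(4,4,5,5-tetramethyl-1,3,2-dioxaborolan-2-yl)benzoate
Product: 9 methyl 3-{5,7-bis(benzyloxy)-2-[4-(methoxymethoxy)phenyl]-4-oxo-4H-chromen-8-yl}-4-(methoxymethoxy)benzoate
Conditions: 3 (1.3 equiv), Pd(OAc)2 (5 mol %), SPhos (10 mol %), K3PO4 (3 equiv), 1,4-dioxane/H2O (5:1), 90 °C
Reagents that add atoms: none
Why: Suzuki–Miyaura coupling of the electron-rich, doubly ortho-substituted aryl iodide with the ortho-alkoxy boronate is the established way to the C8–C3' bond of 8-arylflavones, and the bulky electron-rich SPhos ligand on zerovalent palladium is suited to such hindered partners.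

Step 7
Reactants: 9 methyl 3-{5,7-bis(benzyloxy)-2-[4-(methoxymethoxy)phenyl]-4-oxo-4H-chromen-8-yl}-4-(methoxymethoxy)benzoate
Product: 10 methyl 3-{5,7-dihydroxy-2-[4-(methoxymethoxy)phenyl]-4-oxo-4H-chromen-8-yl}-4-(methoxymethoxy)benzoate
Conditions: H2 (1 atm), Pd/C (10 wt %), EtOAc/MeOH (1:1), rt
Reagents that add atoms: none
Why: Hydrogenolysis of the two benzyl ethers over palladium on carbon at atmospheric pressure should leave the MOM acetals, the ester and the flavone C2=C3 bond untouched, and it is done before any alkene is present.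

Step 8
Reactants: 10 methyl 3-{5,7-dihydroxy-2-[4-(methoxymethoxy)phenyl]-4-oxo-4H-chromen-8-yl}-4-(methoxymethoxy)benzoate
Product: 11 methyl 3-{5-hydroxy-2-[4-(methoxymethoxy)phenyl]-7-[(3-methylbut-2-en-1-yl)oxy]-4-oxo-4H-chromen-8-yl}-4-(methoxymethoxy)benzoate
Conditions: prenyl bromide (1.15 equiv), K2CO3 (1.5 equiv), acetone, 50 °C
Reagents that add atoms: 1-bromo-3-methylbut-2-ene (prenyl bromide), CC(C)=CCBr
Why: Williamson etherification takes place at the acidic, non-chelated 7-hydroxyl while the 5-hydroxyl, hydrogen-bonded to the C4 carbonyl, stays free, which is the usual selectivity of 5,7-dihydroxyflavones.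

Step 9
Reactants: 11 methyl 3-{5-hydroxy-2-[4-(methoxymethoxy)phenyl]-7-[(3-methylbut-2-en-1-yl)oxy]-4-oxo-4H-chromen-8-yl}-4-(methoxymethoxy)benzoate
Product: 12 3-{5-hydroxy-2-[4-(methoxymethoxy)phenyl]-7-[(3-methylbut-2-en-1-yl)oxy]-4-oxo-4H-chromen-8-yl}-4-(methoxymethoxy)benzoic acid
Conditions: LiOH·H2O (5 equiv), THF/MeOH/H2O (3:1:1), 45 °C; cold 1 M HCl to pH 3
Reagents that add atoms: lithium hydroxide (hydroxide oxygen), [Li+].[OH-]
Why: Saponification (acyl-oxygen cleavage by hydroxide) of the methyl benzoate is compatible with the prenyl ether and the acetals, and the 5-phenoxide formed in base protects the pyranone against ring opening.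

Step 10
Reactants: 13 4-hydroxy-6-methyl-2H-pyran-2-one
Product: 14 4-hydroxy-6-(2-oxopropyl)-2H-pyran-2-one
Conditions: LiN(i-Pr)2 (2.3 equiv, commercial solution), THF, −78 °C; MeC(O)N(OMe)Me (1.1 equiv), −78 to −20 °C; then 1 M HCl
Reagents that add atoms: N-methoxy-N-methylacetamide, CC(=O)N(C)OC
Why: Double deprotonation gives the O,C-dianion whose C6-methyl carbanion (the last formed and most nucleophilic site) is acylated by the Weinreb amide, the chelated tetrahedral adduct preventing a second addition, which is the known side-chain acylation of triacetic acid lactone.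

Step 11
Reactants: 12 3-{5-hydroxy-2-[4-(methoxymethoxy)phenyl]-7-[(3-methylbut-2-en-1-yl)oxy]-4-oxo-4H-chromen-8-yl}-4-(methoxymethoxy)benzoic acid; 14 4-hydroxy-6-(2-oxopropyl)-2H-pyran-2-one
Product: 16 5-hydroxy-8-{5-[4-(4-hydroxy-2-oxo-2H-pyran-6-yl)-3-oxobutanoyl]-2-(methoxymethoxy)phenyl}-2-[4-(methoxymethoxy)phenyl]-7-[(3-methylbut-2-en-1-yl)oxy]-4H-chromen-4-one, via acyl imidazole 15 (not isolated)
Conditions: (a) 12, CDI (1.1 equiv), THF, rt, then Ar sparge to expel CO2; (b) 14 (4.5 equiv), LiN(i-Pr)2 (13.5 equiv, commercial solution), THF, −78 to 0 °C, recool to −78 °C, add solution (a), −78 to −30 °C; cold 1 M HCl to pH 3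
Reagents that add atoms: 1,1'-carbonyldiimidazole, O=C(n1ccnc1)n1ccnc1 (its imidazolyl group is carried only by intermediate 15)
Why: The acid is activated as its acyl imidazole and attacked by the terminal methylene of the trilithium trianion of 14, the last-formed and most reactive carbanion, in a Claisen-type C-acylation of a polyanion; the surplus trianion absorbs the protons of the 5-hydroxyl, of the released imidazole and of the more acidic product, and the 5-phenoxide so formed deactivates flavone unit 2 toward addition.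

Step 12
Reactants: 16 5-hydroxy-8-{5-[4-(4-hydroxy-2-oxo-2H-pyran-6-yl)-3-oxobutanoyl]-2-(methoxymethoxy)phenyl}-2-[4-(methoxymethoxy)phenyl]-7-[(3-methylbut-2-en-1-yl)oxy]-4H-chromen-4-one
Product: 18 1-[3-{5-hydroxy-2-[4-(methoxymethoxy)phenyl]-7-[(3-methylbut-2-en-1-yl)oxy]-4-oxo-4H-chromen-8-yl}-4-(methoxymethoxy)phenyl]-3-(2,4,6-trihydroxyphenyl)propane-1,3-dione, via tetraoxo methyl ester 17 (not isolated)
Conditions: Mg(OMe)2 (10 equiv, solution in MeOH), anhydrous MeOH, 65 °C, Ar; cold 1 M HCl to pH 3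
Reagents that add atoms: magnesium methoxide, CO[Mg]OC (its methoxy group is carried only by intermediate 17)
Why: Proposed new method: methoxide from Mg(OMe)2 adds to the lactone carbonyl of the 4-hydroxy-2-pyrone and opens it to the magnesium-chelated methyl 3,5,7,9-tetraoxo ester 17, in which the methylene C4a (atom labels are those of the future unit 1 flavone), flanked by the C4 and C5 carbonyls, attacks the terminal ester carbon C8a and expels methoxide, after which the cyclic triketone tautomerises irreversibly to the aromatic phloroglucinol. The closest known reaction type is the magnesium-alkoxide-mediated Claisen cyclisation of 3,5,7-triketo esters and of their 4-hydroxy-2-pyrone forms to acylphloroglucinols, whereas the present chain is one carbonyl longer and ends in a hindered biaryl ketone. Ring A closes in a 6-exo-trig acyl substitution (enolate carbon C4a onto the ester carbonyl), which forms the single bond C4a–C8a. No stereocentre is created. The step needs the Claisen closure to win over three aldol foldings (C8 onto C4, C3 onto C7, C6 onto C2), and this should be secured because in anhydrous Mg(OMe)2 every ketone is tied up as a chelated enolate while the ester remains the only free electrophile, because the aryl ketone C2 is deactivated by the para-alkoxy ring B, and because aromatisation drains the Claisen product, ring A being symmetric so that only one such product exists. The chelated 5-phenoxide shields flavone unit 2 from methoxide, and the prenyl ether and MOM acetals are inert to base.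

Step 13
Reactants: 18 1-[3-{5-hydroxy-2-[4-(methoxymethoxy)phenyl]-7-[(3-methylbut-2-en-1-yl)oxy]-4-oxo-4H-chromen-8-yl}-4-(methoxymethoxy)phenyl]-3-(2,4,6-trihydroxyphenyl)propane-1,3-dione
Product: 20 8-[5-(5,7-dihydroxy-4-oxo-4H-chromen-2-yl)-2-hydroxyphenyl]-5-hydroxy-2-(4-hydroxyphenyl)-7-[(3-methylbut-2-en-1-yl)oxy]-4H-chromen-4-one, via bis-MOM biflavone 19 (not isolated)
Conditions: HCl (1.25 M in MeOH), THF/MeOH, 45 °C, stopped as soon as the MOM groups are gone
Reagents that add atoms: none
Why: Acid catalysis closes ring C by attack of a ring A hydroxyl on the aryl ketone C2 (6-exo-trig hemiketal formation) and dehydration, the last stage of a Baker–Venkataraman-type flavone synthesis in which either ortho hydroxyl gives the same product, while methanolysis of the two MOM acetals occurs under the same dilute, merely warm conditions chosen to spare the prenyl ether.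

Compound list
1 | methyl 3-bromo-4-hydroxybenzoate | COC(=O)c1ccc(O)c(Br)c1 | starting material
2 | methyl 3-bromo-4-(methoxymethoxy)benzoate | COCOc1ccc(C(=O)OC)cc1Br | intermediate
3 | methyl 4-(methoxymethoxy)-3-(4,4,5,5-tetramethyl-1,3,2-dioxaborolan-2-yl)benzoate | COCOc1ccc(C(=O)OC)cc1B1OC(C)(C)C(C)(C)O1 | intermediate
4 | 1-[2,4-bis(benzyloxy)-6-hydroxyphenyl]ethan-1-one | CC(=O)c1c(O)cc(OCc2ccccc2)cc1OCc1ccccc1 | starting material
5 | 1-[4,6-bis(benzyloxy)-2-hydroxy-3-iodophenyl]ethan-1-one | CC(=O)c1c(O)c(I)c(OCc2ccccc2)cc1OCc1ccccc1 | intermediate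
6 | 4-(methoxymethoxy)benzaldehyde | COCOc1ccc(C=O)cc1 | starting material
7 | (2E)-1-[4,6-bis(benzyloxy)-2-hydroxy-3-iodophenyl]-3-[4-(methoxymethoxy)phenyl]prop-2-en-1-one | COCOc1ccc(/C=C/C(=O)c2c(O)c(I)c(OCc3ccccc3)cc2OCc2ccccc2)cc1 | intermediate
8 | 5,7-bis(benzyloxy)-8-iodo-2-[4-(methoxymethoxy)phenyl]-4H-chromen-4-one | COCOc1ccc(-c2cc(=O)c3c(OCc4ccccc4)cc(OCc4ccccc4)c(I)c3o2)cc1 | intermediate
9 | methyl 3-{5,7-bis(benzyloxy)-2-[4-(methoxymethoxy)phenyl]-4-oxo-4H-chromen-8-yl}-4-(methoxymethoxy)benzoate | COCOc1ccc(-c2cc(=O)c3c(OCc4ccccc4)cc(OCc4ccccc4)c(-c4cc(C(=O)OC)ccc4OCOC)c3o2)cc1 | intermediate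
10 | methyl 3-{5,7-dihydroxy-2-[4-(methoxymethoxy)phenyl]-4-oxo-4H-chromen-8-yl}-4-(methoxymethoxy)benzoate | COCOc1ccc(-c2cc(=O)c3c(O)cc(O)c(-c4cc(C(=O)OC)ccc4OCOC)c3o2)cc1 | intermediate
11 | methyl 3-{5-hydroxy-2-[4-(methoxymethoxy)phenyl]-7-[(3-methylbut-2-en-1-yl)oxy]-4-oxo-4H-chromen-8-yl}-4-(methoxymethoxy)benzoate | COCOc1ccc(-c2cc(=O)c3c(O)cc(OCC=C(C)C)c(-c4cc(C(=O)OC)ccc4OCOC)c3o2)cc1 | intermediate
12 | 3-{5-hydroxy-2-[4-(methoxymethoxy)phenyl]-7-[(3-methylbut-2-en-1-yl)oxy]-4-oxo-4H-chromen-8-yl}-4-(methoxymethoxy)benzoic acid | COCOc1ccc(-c2cc(=O)c3c(O)cc(OCC=C(C)C)c(-c4cc(C(=O)O)ccc4OCOC)c3o2)cc1 | intermediate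
13 | 4-hydroxy-6-methyl-2H-pyran-2-one | Cc1cc(O)cc(=O)o1 | starting material
14 | 4-hydroxy-6-(2-oxopropyl)-2H-pyran-2-one | CC(=O)Cc1cc(O)cc(=O)o1 | intermediate
15 | 5-hydroxy-8-[5-(1H-imidazole-1-carbonyl)-2-(methoxymethoxy)phenyl]-2-[4-(methoxymethoxy)phenyl]-7-[(3-methylbut-2-en-1-yl)oxy]-4H-chromen-4-one | COCOc1ccc(-c2cc(=O)c3c(O)cc(OCC=C(C)C)c(-c4cc(C(=O)n5ccnc5)ccc4OCOC)c3o2)cc1 | intermediate
16 | 5-hydroxy-8-{5-[4-(4-hydroxy-2-oxo-2H-pyran-6-yl)-3-oxobutanoyl]-2-(methoxymethoxy)phenyl}-2-[4-(methoxymethoxy)phenyl]-7-[(3-methylbut-2-en-1-yl)oxy]-4H-chromen-4-one | CC(C)=CCOc1cc(O)c2c(=O)cc(-c3ccc(OCOC)cc3)oc2c1-c1cc(C(=O)CC(=O)Cc2cc(O)cc(=O)o2)ccc1OCOC | intermediate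
17 | methyl 9-[3-{5-hydroxy-2-[4-(methoxymethoxy)phenyl]-7-[(3-methylbut-2-en-1-yl)oxy]-4-oxo-4H-chromen-8-yl}-4-(methoxymethoxy)phenyl]-3,5,7,9-tetraoxononanoate | CC(C)=CCOc1cc(O)c2c(=O)cc(-c3ccc(OCOC)cc3)oc2c1-c1cc(C(=O)CC(=O)CC(=O)CC(=O)CC(=O)OC)ccc1OCOC | intermediate
18 | 1-[3-{5-hydroxy-2-[4-(methoxymethoxy)phenyl]-7-[(3-methylbut-2-en-1-yl)oxy]-4-oxo-4H-chromen-8-yl}-4-(methoxymethoxy)phenyl]-3-(2,4,6-trihydroxyphenyl)propane-1,3-dione | CC(C)=CCOc1cc(O)c2c(=O)cc(-c3ccc(OCOC)cc3)oc2c1-c1cc(C(=O)CC(=O)c2c(O)cc(O)cc2O)ccc1OCOC | intermediate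
19 | 8-[5-(5,7-dihydroxy-4-oxo-4H-chromen-2-yl)-2-(methoxymethoxy)phenyl]-5-hydroxy-2-[4-(methoxymethoxy)phenyl]-7-[(3-methylbut-2-en-1-yl)oxy]-4H-chromen-4-one | CC(C)=CCOc1cc(O)c2c(=O)cc(-c3ccc(OCOC)cc3)oc2c1-c1cc(-c2cc(=O)c3c(O)cc(O)cc3o2)ccc1OCOC | intermediate
20 | 8-[5-(5,7-dihydroxy-4-oxo-4H-chromen-2-yl)-2-hydroxyphenyl]-5-hydroxy-2-(4-hydroxyphenyl)-7-[(3-methylbut-2-en-1-yl)oxy]-4H-chromen-4-one | CC(C)=CCOc1cc(O)c2c(=O)cc(-c3ccc(O)cc3)oc2c1-c1cc(-c2cc(=O)c3c(O)cc(O)cc3o2)ccc1O | target

Total step count: 13. Longest linear sequence: 10 steps (steps 3 to 9, then 11, 12 and 13, counted from acetophenone 4).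

Steps most likely to fail

Step 12. The unmasked polyanionic chain may fold by one of the aldol modes instead of the Claisen mode, or the pyrone may resist opening, so that ring A is not formed cleanly. The fallback sets out from acid 12 and buys ring A instead of building it. Acid 12 is esterified (EDC·HCl, DMAP, CH2Cl2, rt) with commercial 1-[2-hydroxy-4,6-bis(methoxymethoxy)phenyl]ethan-1-one to give the aryl ester 2-acetyl-3,5-bis(methoxymethoxy)phenyl benzoate F1. A Baker–Venkataraman rearrangement (KOH, pyridine, 50 °C) then moves the aroyl group to carbon and should give the ring A bis-MOM 1,3-diketone F2. Treating F2 with HCl in MeOH/THF as in step 13 closes ring C and removes all four MOM groups, so the fallback comes back to the route at 20.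

Step 11. Proton transfer from the electrophile may quench the trianion faster than it is acylated, or the carbanion may add to the pyranone of flavone unit 2. The fallback sets out from acyl imidazole 15 and forms the C3–C4 bond instead of C2–C3. Compound 15 is condensed with Mg(O2CCH2CO2Me)2 in THF at rt to 40 °C (decarboxylative Claisen condensation), which should give the β-keto ester methyl 3-aryl-3-oxopropanoate F3. The lithium enolate of F3 is then added to the dianion of pyrone 13 (LiN(i-Pr)2, THF, −78 to 0 °C). The C6-methyl carbanion attacks the ester group in the known, if less efficient, two-carbonyl acylation of a dicarbonyl dianion by a β-keto ester salt, and the fallback comes back to the route at 16.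

Step 13. Protonation of the prenyl ether may lead to loss or solvolysis of the prenyl group before both MOM acetals are cleaved. The fallback sets out from 18 and separates the two events. Heating 18 in AcOH buffered with NaOAc at 80 °C should only cyclodehydrate it to the bis-MOM biflavone 19, which is isolated. The acetals of 19 are then cleaved without Brønsted acid by ZnBr2 and n-PrSH in CH2Cl2 at 0 °C (thiol-assisted Lewis-acid transacetalisation), and the fallback comes back to the route at 20.

Further compounds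
F1 | step 12 | 2-acetyl-3,5-bis(methoxymethoxy)phenyl 3-{5-hydroxy-2-[4-(methoxymethoxy)phenyl]-7-[(3-methylbut-2-en-1-yl)oxy]-4-oxo-4H-chromen-8-yl}-4-(methoxymethoxy)benzoate | COCOc1ccc(-c2cc(=O)c3c(O)cc(OCC=C(C)C)c(-c4cc(C(=O)Oc5cc(OCOC)cc(OCOC)c5C(C)=O)ccc4OCOC)c3o2)cc1
F2 | step 12 | 1-[2-hydroxy-4,6-bis(methoxymethoxy)phenyl]-3-[3-{5-hydroxy-2-[4-(methoxymethoxy)phenyl]-7-[(3-methylbut-2-en-1-yl)oxy]-4-oxo-4H-chromen-8-yl}-4-(methoxymethoxy)phenyl]propane-1,3-dione | COCOc1ccc(-c2cc(=O)c3c(O)cc(OCC=C(C)C)c(-c4cc(C(=O)CC(=O)c5c(O)cc(OCOC)cc5OCOC)ccc4OCOC)c3o2)cc1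
F3 | step 11 | methyl 3-[3-{5-hydroxy-2-[4-(methoxymethoxy)phenyl]-7-[(3-methylbut-2-en-1-yl)oxy]-4-oxo-4H-chromen-8-yl}-4-(methoxymethoxy)phenyl]-3-oxopropanoate | COCOc1ccc(-c2cc(=O)c3c(O)cc(OCC=C(C)C)c(-c4cc(C(=O)CC(=O)OC)ccc4OCOC)c3o2)cc1
F0 | step 13 | none | none
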